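The 1,2-dioxane is disconnected at C4–C5 (C4 = lactone carbinol carbon, C5 = ring CH2). Both atoms lie β to a peroxide oxygen, so the bond is made under neutral conditions as an alkene: ring-closing metathesis of an acyclic dialkyl peroxide carrying a vinyl group on quaternary C6 and an isopropenyl group plus CH2CO2H on C3 closes the 3,6-dihydro-1,2-dioxine. The step exploits that C4–C5 is flanked by the two peroxide carbons C3 and C6 and that C4 is γ to the carboxyl carbon C1: the new C4=C5 alkene is then converted by iodolactonization and deiodination into the cis-fused γ-lactone, C4 being set from C3.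

Key step: step 10

Remark: atoms are numbered C1 (lactone C=O), C2 (CH2), C3 (CH–OO), C4 (C(CH3)–O), C5 (ring CH2), C6 (C(CH3)–OO), which makes the target (3R,4R,6S); (S)-2-methylglycidol, silane 1 and both enantiomers of the prolinol silyl ether catalyst are taken as purchasable.

Step 1
Reactants: 1 (4-bromophenoxy)triisopropylsilane; 2 1,9-dibromononane
Product: 4 [4-(9-bromononyl)phenoxy]triisopropylsilane, via arylmagnesium bromide 3 (not isolated)
Conditions: 1, Mg, THF, 65 °C; then 2 (3 equiv), Li2CuCl4 (3 mol%), THF, −10 to 20 °C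
Reagents that add atoms: none
Why: Copper-catalysed Grignard cross-coupling (Kochi coupling) of the aryl Grignard reagent with a primary alkyl bromide, the excess of dibromide keeping double arylation low; no stereocenter is formed.

Step 2
Reactants: 5 (S)-2-methylglycidol
Product: 6 (R)-2-methylglycidyl tosylate
Conditions: TsCl, Et3N, DMAP (cat.), CH2Cl2, 0 °C
Reagents that add atoms: 4-toluenesulfonyl chloride, Cc1ccc(cc1)S(Cl)(=O)=O
Why: O-Sulfonylation of the primary alcohol, which leaves the quaternary stereocenter untouched (the descriptor changes from S to R by priority only).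

Step 3
Reactants: 4 [4-(9-bromononyl)phenoxy]triisopropylsilane; 6 (R)-2-methylglycidyl tosylate
Product: 9 (R)-2-methyl-2-{10-[4-(triisopropylsilyloxy)phenyl]decyl}oxirane, via alkylmagnesium bromide 7 (not isolated), via hydroxy tosylate 8 (not isolated)
Conditions: 4, Mg, THF, 40 °C; then 6, CuI (10 mol%), THF, −40 to 0 °C; crude after aqueous work-up, NaH, THF, 0 to 20 °C
Reagents that add atoms: none
Why: Copper-catalysed Grignard opening of the epoxide at its CH2 terminus (faster than displacement of the neopentyl-type tosylate) followed by Williamson closure of the tertiary alkoxide onto CH2OTs; neither event touches the stereocenter, so its configuration comes from 5.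

Step 4
Reactants: 9 (R)-2-methyl-2-{10-[4-(triisopropylsilyloxy)phenyl]decyl}oxirane
Product: 10 (S)-2-hydroperoxy-2-methyl-12-[4-(triisopropylsilyloxy)phenyl]dodecan-1-ol
Conditions: H2O2 (anhydrous, in Et2O, 10 equiv), H3PMo12O40 (5 mol%), Et2O, 20 °C
Reagents that add atoms: hydrogen peroxide, OO
Why: Molybdenum-catalysed perhydrolysis of a 2,2-disubstituted epoxide, in which H2O2 should open the activated oxirane at the tertiary carbon with inversion (SN2-like) and thereby set C6.

Step 5
Reactants: 11 methacrolein; 12 (triphenylphosphoranylidene)acetaldehyde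
Product: 13 (E)-4-methylpenta-2,4-dienal
Conditions: 11 (3 equiv), toluene, 80 °C
Reagents that add atoms: none
Why: Wittig two-carbon homologation with a formyl-stabilised ylide, which should give the E-enal, the excess of 11 suppressing a second homologation.

Step 6
Reactants: 10 (S)-2-hydroperoxy-2-methyl-12-[4-(triisopropylsilyloxy)phenyl]dodecan-1-ol; 13 (E)-4-methylpenta-2,4-dienal
Product: 14 (3R)-3-({(2S)-1-hydroxy-2-methyl-12-[4-(triisopropylsilyloxy)phenyl]dodecan-2-yl}peroxy)-4-methylpent-4-enal
Conditions: 13 (2.5 equiv), (R)-2-{bis[3,5-bis(trifluoromethyl)phenyl][(trimethylsilyl)oxy]methyl}pyrrolidine (20 mol%), toluene, 0 °C; used at once in step 7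
Reagents that add atoms: none
Why: Iminium-catalysed asymmetric conjugate addition of a hydroperoxide to an enal (peroxy-Michael β-peroxidation), in which the (R)-catalyst shields the Si face of C3 of the s-trans E-iminium ion so that the hydroperoxide should add to the Re face and set C3 as R under catalyst control, β-attack being the usual course for heteroatom nucleophiles on such iminium ions.

Step 7
Reactants: 14 (3R)-3-({(2S)-1-hydroxy-2-methyl-12-[4-(triisopropylsilyloxy)phenyl]dodecan-2-yl}peroxy)-4-methylpent-4-enal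
Product: 15 (3R)-3-({(2S)-1-hydroxy-2-methyl-12-[4-(triisopropylsilyloxy)phenyl]dodecan-2-yl}peroxy)-4-methylpent-4-enoic acid
Conditions: NaClO2, NaH2PO4, 2-methyl-2-butene, t-BuOH/H2O, 0 °C
Reagents that add atoms: sodium chlorite, [Na+].[O-]Cl=O
Why: Pinnick (chlorite) oxidation of the aldehyde under buffered, mildly acidic conditions with an alkene scavenger for hypochlorite, which leaves alcohol, isopropenyl group and peroxide alone and removes the retro-Michael-prone aldehyde.

Step 8
Reactants: 15 (3R)-3-({(2S)-1-hydroxy-2-methyl-12-[4-(triisopropylsilyloxy)phenyl]dodecan-2-yl}peroxy)-4-methylpent-4-enoic acid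
Product: 16 (3R)-4-methyl-3-({(2S)-2-methyl-1-oxo-12-[4-(triisopropylsilyloxy)phenyl]dodecan-2-yl}peroxy)pent-4-enoic acid
Conditions: Dess–Martin periodinane, CH2Cl2, 0 to 20 °C
Reagents that add atoms: none
Why: Dess–Martin oxidation of the neopentyl-type primary alcohol to a non-enolisable α-peroxy aldehyde under non-basic conditions, with no stereocenter affected.

Step 9
Reactants: 16 (3R)-4-methyl-3-({(2S)-2-methyl-1-oxo-12-[4-(triisopropylsilyloxy)phenyl]dodecan-2-yl}peroxy)pent-4-enoic acid
Product: 17 (3R)-4-methyl-3-({(3S)-3-methyl-13-[4-(triisopropylsilyloxy)phenyl]tridec-1-en-3-yl}peroxy)pent-4-enoic acid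
Conditions: Ph3PCH3Br (3.0 equiv), KN(SiMe3)2 (2.9 equiv), THF, −78 to 0 °C; work-up at pH 4
Reagents that add atoms: methyltriphenylphosphonium bromide (as its ylide), C[P+](c1ccccc1)(c1ccccc1)c1ccccc1.[Br-]
Why: Wittig methylenation of the aldehyde, the first equivalent of ylide turning the acid into its carboxylate, which protects C2–H from base-induced loss of the β-peroxide.

Step 10
Reactants: 17 (3R)-4-methyl-3-({(3S)-3-methyl-13-[4-(triisopropylsilyloxy)phenyl]tridec-1-en-3-yl}peroxy)pent-4-enoic acid
Product: 18 2-[(3R,6S)-4,6-dimethyl-6-{10-[4-(triisopropylsilyloxy)phenyl]decyl}-3,6-dihydro-1,2-dioxin-3-yl]acetic acid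
Conditions: second-generation Grubbs catalyst (H2IMes)(PCy3)Cl2Ru=CHPh (5–10 mol%), CH2Cl2 (0.005 M), 40 °C
Reagents that add atoms: none
Why: Ring-closing olefin metathesis: the ruthenium alkylidene exchanges onto the vinyl group at C6, adds [2+2] to the isopropenyl group at C3 and cycloreverts, expelling ethylene and forming C4=C5. The closest known reaction type is ring-closing metathesis of a monosubstituted with a 1,1-disubstituted alkene to a trisubstituted six-membered cycloalkene, with a vinyl group on an oxygen-bearing quaternary carbon as loading site, run here with a dialkyl peroxide in the tether as in metathesis of other peroxide-containing alkenes. The only ring closed is the 3,6-dihydro-1,2-dioxine, formed in the six-membered alkene–alkene metathesis mode (C5 of the vinyl group to C4 of the isopropenyl group). No stereocenter is created, C3 (R) and C6 (S) are carried through unchanged, and C4 is set from C3 in step 11. The step needs chemoselectivity of the alkylidene for the two C=C bonds over the O–O bond and over isomerisation of the allylic C3–H peroxide, which the neutral, non-basic and non-reducing conditions, high dilution and the gem-disubstitution at C6 that favours the folded conformer are expected to secure.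

Step 11
Reactants: 18 2-[(3R,6S)-4,6-dimethyl-6-{10-[4-(triisopropylsilyloxy)phenyl]decyl}-3,6-dihydro-1,2-dioxin-3-yl]acetic acid
Product: 19 (3R,4S,5R,6S)-5-iodo-O-triisopropylsilylplakortolide S (cis-fused iodolactone, iodine trans to the lactone oxygen)
Conditions: I2, NaHCO3, MeCN/H2O, 0 °C, dark
Reagents that add atoms: iodine, II
Why: Iodolactonization, in which the carboxylate opens the iodonium ion at the more substituted C4 in a 5-exo anti addition from the ring face carrying the CH2CO2H arm, so only the cis-fused γ-lactone can form and C4 is set by C3.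

Step 12
Reactants: 19 (3R,4S,5R,6S)-5-iodo-O-triisopropylsilylplakortolide S
Product: 20 (3R,4R,6S)-O-triisopropylsilylplakortolide S
Conditions: Bu3SnH (3 equiv, 0.3 M), Et3B (0.2 equiv), air, toluene, 0 °C
Reagents that add atoms: none
Why: Radical-chain hydrodeiodination started at low temperature, in which the C5 radical should be quenched by the concentrated stannane faster than it can attack the O–O bond; the C5 stereocenter disappears.

Step 13
Reactants: 20 (3R,4R,6S)-O-triisopropylsilylplakortolide S
Product: 21 plakortolide S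
Conditions: Bu4NF, AcOH (1:1), THF, 0 °C
Reagents that add atoms: none
Why: Fluoride cleavage of the aryl silyl ether, buffered with acetic acid so that the base-sensitive β-peroxy lactone is not exposed to free fluoride or phenoxide.

Compound list
1 | (4-bromophenoxy)triisopropylsilane | CC(C)[Si](Oc1ccc(Br)cc1)(C(C)C)C(C)C | starting material
2 | 1,9-dibromononane | BrCCCCCCCCCBr | starting material
3 | [4-(triisopropylsilyloxy)phenyl]magnesium bromide | CC(C)[Si](Oc1ccc([Mg]Br)cc1)(C(C)C)C(C)C | intermediate
4 | [4-(9-bromononyl)phenoxy]triisopropylsilane | BrCCCCCCCCCc1ccc(O[Si](C(C)C)(C(C)C)C(C)C)cc1 | intermediate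
5 | (S)-2-methylglycidol, [(2S)-2-methyloxiran-2-yl]methanol | C[C@@]1(CO1)CO | starting material
6 | (R)-2-methylglycidyl tosylate, [(2R)-2-methyloxiran-2-yl]methyl 4-methylbenzenesulfonate | C[C@@]1(CO1)COS(=O)(=O)c1ccc(C)cc1 | intermediate
7 | {9-[4-(triisopropylsilyloxy)phenyl]nonyl}magnesium bromide | Br[Mg]CCCCCCCCCc1ccc(O[Si](C(C)C)(C(C)C)C(C)C)cc1 | intermediate
8 | (2R)-2-hydroxy-2-methyl-12-[4-(triisopropylsilyloxy)phenyl]dodecyl 4-methylbenzenesulfonate | C[C@@](O)(CCCCCCCCCCc1ccc(O[Si](C(C)C)(C(C)C)C(C)C)cc1)COS(=O)(=O)c1ccc(C)cc1 | intermediate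
9 | (R)-2-methyl-2-{10-[4-(triisopropylsilyloxy)phenyl]decyl}oxirane | C[C@@]1(CCCCCCCCCCc2ccc(O[Si](C(C)C)(C(C)C)C(C)C)cc2)CO1 | intermediate
10 | (S)-2-hydroperoxy-2-methyl-12-[4-(triisopropylsilyloxy)phenyl]dodecan-1-ol | C[C@](OO)(CCCCCCCCCCc1ccc(O[Si](C(C)C)(C(C)C)C(C)C)cc1)CO | intermediate
11 | methacrolein | CC(=C)C=O | starting material
12 | (triphenylphosphoranylidene)acetaldehyde | O=CC=P(c1ccccc1)(c1ccccc1)c1ccccc1 | starting material
13 | (E)-4-methylpenta-2,4-dienal | CC(=C)/C=C/C=O | intermediate
14 | (3R)-3-({(2S)-1-hydroxy-2-methyl-12-[4-(triisopropylsilyloxy)phenyl]dodecan-2-yl}peroxy)-4-methylpent-4-enal | C[C@](OO[C@H](CC=O)C(C)=C)(CCCCCCCCCCc1ccc(O[Si](C(C)C)(C(C)C)C(C)C)cc1)CO | intermediate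
15 | (3R)-3-({(2S)-1-hydroxy-2-methyl-12-[4-(triisopropylsilyloxy)phenyl]dodecan-2-yl}peroxy)-4-methylpent-4-enoic acid | C[C@](OO[C@H](CC(O)=O)C(C)=C)(CCCCCCCCCCc1ccc(O[Si](C(C)C)(C(C)C)C(C)C)cc1)CO | intermediate
16 | (3R)-4-methyl-3-({(2S)-2-methyl-1-oxo-12-[4-(triisopropylsilyloxy)phenyl]dodecan-2-yl}peroxy)pent-4-enoic acid | C[C@](OO[C@H](CC(O)=O)C(C)=C)(CCCCCCCCCCc1ccc(O[Si](C(C)C)(C(C)C)C(C)C)cc1)C=O | intermediate
17 | (3R)-4-methyl-3-({(3S)-3-methyl-13-[4-(triisopropylsilyloxy)phenyl]tridec-1-en-3-yl}peroxy)pent-4-enoic acid | C[C@](OO[C@H](CC(O)=O)C(C)=C)(CCCCCCCCCCc1ccc(O[Si](C(C)C)(C(C)C)C(C)C)cc1)C=C | intermediate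
18 | 2-[(3R,6S)-4,6-dimethyl-6-{10-[4-(triisopropylsilyloxy)phenyl]decyl}-3,6-dihydro-1,2-dioxin-3-yl]acetic acid | C[C@]1(CCCCCCCCCCc2ccc(O[Si](C(C)C)(C(C)C)C(C)C)cc2)C=C(C)[C@@H](CC(O)=O)OO1 | intermediate
19 | (3R,4S,5R,6S)-5-iodo-O-triisopropylsilylplakortolide S (cis-fused peroxy lactone, I at C5 trans to the lactone oxygen) | C[C@]1(CCCCCCCCCCc2ccc(O[Si](C(C)C)(C(C)C)C(C)C)cc2)[C@H](I)[C@@]3(C)OC(=O)C[C@H]3OO1 | intermediate
20 | (3R,4R,6S)-O-triisopropylsilylplakortolide S | C[C@]1(CCCCCCCCCCc2ccc(O[Si](C(C)C)(C(C)C)C(C)C)cc2)C[C@@]3(C)OC(=O)C[C@H]3OO1 | intermediate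
21 | plakortolide S, (3R,4R,6S) | C[C@]1(CCCCCCCCCCc2ccc(O)cc2)C[C@@]2(C)OC(=O)C[C@H]2OO1 | target

Total step count: 13. Longest linear sequence: 11 steps (1, 3, 4, 6, 7, 8, 9, 10, 11, 12, 13).

Steps most likely to fail

Step 6. The hydroperoxide may add to the unsubstituted terminus of the dienyl iminium ion (1,6-addition) instead of C3. The intermediate enamine may also displace alkoxide from the O–O bond to give an epoxy aldehyde, or the neighbouring hydroxyl may condense with the aldehyde. The fallback sets out from 10 and comes back to the route at 18; it blocks the diene terminus with a group that metathesis later expels. α-Methyl-trans-cinnamaldehyde and ylide 12 give (2E,4E)-4-methyl-5-phenylpenta-2,4-dienal F1, a styryl-type enal of the kind that reacts at the β-carbon under iminium catalysis. Peroxidation of F1 with 10 under the conditions of step 6 should give (3R,4E)-3-({(2S)-1-hydroxy-2-methyl-12-[4-(triisopropylsilyloxy)phenyl]dodecan-2-yl}peroxy)-4-methyl-5-phenylpent-4-enal F2. Chlorite oxidation then gives the corresponding pent-4-enoic acid F3, Dess–Martin oxidation the 1-oxo acid F4, and Wittig methylenation the vinyl diene acid F5. Ring-closing metathesis of F5 under the conditions of step 10 expels styrene instead of ethylene and gives 18.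

Step 10. Loading of ruthenium onto the hindered vinyl group at quaternary C6 may be slow. Cleavage of the O–O bond by the divalent ruthenium species, or isomerisation of the allylic peroxide to a hydroxy enone, could then outrun ring closure. The fallback sets out from 16 and comes back at 18; it uses relay ring-closing metathesis. Wittig reaction of 16 with hex-5-enylidenetriphenylphosphorane gives (3R)-4-methyl-3-({(3S,1Z)-3-methyl-13-[4-(triisopropylsilyloxy)phenyl]trideca-1,7-dien... relay triene acid, (3R)-4-methyl-3-({(7S,5Z)-7-methyl-17-[4-(triisopropylsilyloxy)phenyl]heptadeca-1,5-dien-7-yl}peroxy)pent-4-enoic acid F6. The catalyst loads on the unhindered terminal alkene, expels cyclopentene and is thereby delivered to C5, from where it closes onto the isopropenyl group to give 18.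

Step 12. The C5 radical may attack the adjacent O–O bond (intramolecular homolytic substitution to an epoxide and an alkoxyl radical) before hydrogen transfer. The fallback sets out from 18 and comes back at 20 without any radical and without 19 (no new compound, F0). Brønsted-acid hydrolactonization (CF3SO3H, 5 mol%, CH2Cl2, 0 °C) protonates C5 to give the tertiary C4 cation, which the carboxylic acid captures on its own ring face to give the cis-fused lactone.

Further compounds
F1 | step 6 | (2E,4E)-4-methyl-5-phenylpenta-2,4-dienal | O=C/C=C/C(C)=C/c1ccccc1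
F2 | step 6 | (3R,4E)-3-({(2S)-1-hydroxy-2-methyl-12-[4-(triisopropylsilyloxy)phenyl]dodecan-2-yl}peroxy)-4-methyl-5-phenylpent-4-enal | C[C@](OO[C@H](CC=O)/C(C)=C/c1ccccc1)(CCCCCCCCCCc1ccc(O[Si](C(C)C)(C(C)C)C(C)C)cc1)CO
F3 | step 6 | (3R,4E)-3-({(2S)-1-hydroxy-2-methyl-12-[4-(triisopropylsilyloxy)phenyl]dodecan-2-yl}peroxy)-4-methyl-5-phenylpent-4-enoic acid | C[C@](OO[C@H](CC(O)=O)/C(C)=C/c1ccccc1)(CCCCCCCCCCc1ccc(O[Si](C(C)C)(C(C)C)C(C)C)cc1)CO
F4 | step 6 | (3R,4E)-4-methyl-3-({(2S)-2-methyl-1-oxo-12-[4-(triisopropylsilyloxy)phenyl]dodecan-2-yl}peroxy)-5-phenylpent-4-enoic acid | C[C@](OO[C@H](CC(O)=O)/C(C)=C/c1ccccc1)(CCCCCCCCCCc1ccc(O[Si](C(C)C)(C(C)C)C(C)C)cc1)C=O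
F5 | step 6 | (3R,4E)-4-methyl-3-({(3S)-3-methyl-13-[4-(triisopropylsilyloxy)phenyl]tridec-1-en-3-yl}peroxy)-5-phenylpent-4-enoic acid | C[C@](OO[C@H](CC(O)=O)/C(C)=C/c1ccccc1)(CCCCCCCCCCc1ccc(O[Si](C(C)C)(C(C)C)C(C)C)cc1)C=C
F6 | step 10 | (3R)-4-methyl-3-({(7S,5Z)-7-methyl-17-[4-(triisopropylsilyloxy)phenyl]heptadeca-1,5-dien-7-yl}peroxy)pent-4-enoic acid | C[C@](OO[C@H](CC(O)=O)C(C)=C)(CCCCCCCCCCc1ccc(O[Si](C(C)C)(C(C)C)C(C)C)cc1)/C=C\CCCC=C
F0 | step 12 | none | none
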